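## Retrosynthetic overview

1. Locants: ring A is the benzene ring (C4a, C5–C8, C8a). Ring B is the dihydropyran ring (O1, C2, C3, C4, C4a, C8a). The side chain C1'–C13' is counted outward from C2, with methyl branches on C4', C8' and C12' and the alkene at C12'=C13'.
2. Key disconnection C3'–C4'. C3' is an unbranched, non-stereogenic CH2 directly beside the methine stereocentre C4' (H, CH3) and insulated from ring B by C1' and C2'. It can therefore carry first an O-acyl leaving group and then boron at no stereochemical cost, while C4' rides on boron and migrates with retention. Benzoate 9 and boronic ester 22 are tied to one boron atom, joined by a 1,2-shift, and the boron is expelled in the same flask.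
3. Left half 9: rings A and B and C2 are bought as (S)-Trolox, and C2' and C3' come from a Wittig reaction. No ring of the target is formed in the route; the only ring brought in and lost again is the temporary dioxaborolane.
4. Right half 22: C8' comes from SN2 opening of (R)-β-butyrolactone by 4-methylpent-4-enylmagnesium bromide, which also brings the alkene. C5' and the boron come from diborylmethane, and C4' with its methyl comes from a sparteine-controlled lithiated ethyl carbamate. The boron atom thus walks C5' → C4' → C3' and then leaves.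
5. The junction is made saturated, so no hydrogenation follows the arrival of the C12'=C13' alkene. The last step is desilylation.

Key step: step 13

Assumption: 5-bromo-2-methylpent-1-ene 10, diborylmethane 16 and ethyl N,N-diisopropylcarbamate 19 are taken as catalogue chemicals; C8' of the target is S by the CIP rules only because the C12'=C13' double bond raises the rank of the C9' branch.

Abbreviations: TBS = tert-butyldimethylsilyl; TIB = 2,4,6-triisopropylbenzoyl; pin = pinacolato; DIAD = diisopropyl azodicarboxylate; TMEDA = N,N,N',N'-tetramethylethane-1,2-diamine.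

## Route

Step 1
Reactants: 1 (S)-Trolox
Product: 2 methyl (2S)-6-hydroxy-2,5,7,8-tetramethylchromane-2-carboxylate
Conditions: MeOH, cat. H2SO4, reflux
Reagents that add atoms: methanol, CO
Why: Fischer esterification of the carboxylic acid should proceed under acid catalysis and cannot disturb the quaternary C2, which carries no acidic hydrogen.

Step 2
Reactants: 2 methyl (2S)-6-hydroxy-2,5,7,8-tetramethylchromane-2-carboxylate
Product: 3 methyl (2S)-6-(TBS-oxy)-2,5,7,8-tetramethylchromane-2-carboxylate
Conditions: TBSCl, imidazole, DMF, 50 °C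
Reagents that add atoms: tert-butyldimethylsilyl chloride, CC(C)(C)[Si](C)(C)Cl
Why: Imidazole-promoted silyl ether formation masks the acidic, oxidation-prone phenol for all organometallic steps, and mild heating should overcome the two flanking methyl groups.

Step 3
Reactants: 3 methyl (2S)-6-(TBS-oxy)-2,5,7,8-tetramethylchromane-2-carboxylate
Product: 4 (2S)-6-(TBS-oxy)-2,5,7,8-tetramethylchromane-2-carbaldehyde
Conditions: i-Bu2AlH (1.1 equiv), toluene, −78 °C; aq. potassium sodium tartrate
Reagents that add atoms: none
Why: Partial ester reduction with i-Bu2AlH should stop at the aldehyde because the tetrahedral aluminium hemiacetal, stabilised by the neighbouring ring oxygen O1, survives at −78 °C until work-up.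

Step 4
Reactants: 4 (2S)-6-(TBS-oxy)-2,5,7,8-tetramethylchromane-2-carbaldehyde; 5 ethyl (triphenylphosphoranylidene)acetate
Product: 6 ethyl (E)-3-[(2S)-6-(TBS-oxy)-2,5,7,8-tetramethylchroman-2-yl]prop-2-enoate
Conditions: toluene, 90 °C
Reagents that add atoms: none
Why: The Wittig reaction of a stabilised ylide should give the E-enoate and adds C2' and C3', while the non-enolisable aldehyde keeps C2 safe.

Step 5
Reactants: 6 ethyl (E)-3-[(2S)-6-(TBS-oxy)-2,5,7,8-tetramethylchroman-2-yl]prop-2-enoate
Product: 7 ethyl 3-[(2S)-6-(TBS-oxy)-2,5,7,8-tetramethylchroman-2-yl]propanoate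
Conditions: H2 (1 atm), Pd/C, EtOAc, rt
Reagents that add atoms: none
Why: Heterogeneous catalytic hydrogenation saturates the only C=C bond of this half, and the ester, the aryl silyl ether and the fully substituted ring A are inert under one atmosphere of hydrogen.

Step 6
Reactants: 7 ethyl 3-[(2S)-6-(TBS-oxy)-2,5,7,8-tetramethylchroman-2-yl]propanoate
Product: 8 3-[(2S)-6-(TBS-oxy)-2,5,7,8-tetramethylchroman-2-yl]propan-1-ol
Conditions: LiAlH4, THF, 0 °C
Reagents that add atoms: none
Why: Hydride reduction of the ester gives the primary alcohol at C3', and the hindered aryl silyl ether should survive at 0 °C.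

Step 7
Reactants: 8 3-[(2S)-6-(TBS-oxy)-2,5,7,8-tetramethylchroman-2-yl]propan-1-ol
Product: 9 3-[(2S)-6-(TBS-oxy)-2,5,7,8-tetramethylchroman-2-yl]propyl 2,4,6-triisopropylbenzoate
Conditions: 2,4,6-triisopropylbenzoic acid, PPh3, DIAD, THF, 0 °C to rt
Reagents that add atoms: 2,4,6-triisopropylbenzoic acid, CC(C)c1cc(C(C)C)c(C(=O)O)c(C(C)C)c1
Why: The Mitsunobu esterification activates the unhindered primary alcohol instead of the very hindered acid and so installs the directing and leaving group on C3'.

Step 8
Reactants: 10 5-bromo-2-methylpent-1-ene; 11 (R)-β-butyrolactone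
Product: 13 (3R)-3,7-dimethyloct-7-enoic acid, via Grignard reagent 12 (not isolated)
Conditions: 10, Mg, THF, rt to 40 °C; CuBr·SMe2 (10 mol %), THF–Me2S, −30 °C; 11, −30 to 0 °C; aq. HCl
Reagents that add atoms: none
Why: In this copper-catalysed SN2 ring opening of a β-lactone the soft organocopper species attacks the alkyl C–O carbon of the strained ring with inversion, so the R lactone sets C8' in the required sense.

Step 9
Reactants: 13 (3R)-3,7-dimethyloct-7-enoic acid
Product: 14 (3R)-3,7-dimethyloct-7-en-1-ol
Conditions: LiAlH4, Et2O, 0 °C to rt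
Reagents that add atoms: none
Why: Hydride reduction of the carboxylic acid gives the primary alcohol and leaves the isolated alkene and the β-stereocentre untouched.

Step 10
Reactants: 14 (3R)-3,7-dimethyloct-7-en-1-ol
Product: 15 (6R)-8-bromo-2,6-dimethyloct-1-ene
Conditions: CBr4, PPh3, CH2Cl2, 0 °C
Reagents that add atoms: carbon tetrabromide, BrC(Br)(Br)Br
Why: The Appel reaction converts the primary alcohol to the bromide under neutral conditions, so the acid-sensitive 1,1-disubstituted alkene should not migrate.

Step 11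
Reactants: 15 (6R)-8-bromo-2,6-dimethyloct-1-ene; 16 bis(4,4,5,5-tetramethyl-1,3,2-dioxaborolan-2-yl)methane
Product: 18 2-[(4S)-4,8-dimethylnon-8-en-1-yl]-4,4,5,5-tetramethyl-1,3,2-dioxaborolane, via sodium borylmethanide 17 (not isolated)
Conditions: NaOt-Bu, THF, rt
Reagents that add atoms: none
Why: In this deborylative alkylation of a geminal bis(boronate) the alkoxide removes one boryl group, and the boron-stabilised carbanion displaces the primary bromide by SN2, adding C5' together with the boron atom.

Step 12
Reactants: 18 2-[(4S)-4,8-dimethylnon-8-en-1-yl]-4,4,5,5-tetramethyl-1,3,2-dioxaborolane; 19 ethyl N,N-diisopropylcarbamate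
Product: 22 2-[(2R,6S)-6,10-dimethylundec-10-en-2-yl]-4,4,5,5-tetramethyl-1,3,2-dioxaborolane, via lithiated carbamate 20 (not isolated), via boronate complex 21 (not isolated)
Conditions: 19, s-BuLi, (−)-sparteine, Et2O, −78 °C; 18, −78 °C; MgBr2·OEt2, −78 °C to reflux
Reagents that add atoms: none
Why: In this lithiation–borylation (a reagent-controlled Matteson-type homologation) s-BuLi/(−)-sparteine removes the pro-S hydrogen of 19, the S carbenoid 20 is borylated with retention, and the C5' chain then migrates from boron to carbon with inversion as the carbamate leaves, which sets C4' as R.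

Step 13
Reactants: 9 3-[(2S)-6-(TBS-oxy)-2,5,7,8-tetramethylchroman-2-yl]propyl 2,4,6-triisopropylbenzoate; 22 2-[(2R,6S)-6,10-dimethylundec-10-en-2-yl]-4,4,5,5-tetramethyl-1,3,2-dioxaborolane
Product: 27 (2R)-6-(TBS-oxy)-2,5,7,8-tetramethyl-2-[(4R,8S)-4,8,12-trimethyltridec-12-en-1-yl]chromane, via lithiated benzoate 23 (not isolated), via mixed boronate complex 24 (not isolated), via C3'-boronic ester 25 (not isolated), via phenylboronate complex 26 (not isolated)
Conditions: 9 (1.2 equiv), s-BuLi (1.15 equiv), TMEDA, Et2O, −78 °C; 22 (1.0 equiv), −78 °C, then reflux; PhLi (1.1 equiv), THF, −78 to 0 °C; Mn(OAc)3, 4-tert-butylcatechol, rt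
Reagents that add atoms: none
Why: Complexation of s-BuLi to the hindered benzoate carbonyl directs deprotonation to C3'–H of 9, carbenoid 23 adds to the empty orbital of boron in 22 so that both halves are held on one boron atom in 24 by two C–B bonds that the target does not contain, and on warming C4' migrates from boron to C3' antiperiplanar to the departing triisopropylbenzoate, forming the C3'–C4' bond inside this tether. The closest known reaction type is the one-pot lithiation–borylation–protodeboronation of α-methyl-branched secondary pinacol boronic esters with lithiated primary triisopropylbenzoates, that is a stereospecific Matteson-type 1,2-metallate rearrangement followed by an oxidative radical protodeboronation. No ring is closed, and the temporary dioxaborolane ring leaves as PhBpin. No lasting stereocentre is created: C4' migrates with retention because its C–B σ bond is the nucleophile, so the R configuration from step 12 is carried over, whereas the transient stereocentre C3' (both epimers, since achiral TMEDA is used) is erased when PhLi turns 25 into boronate 26, Mn(OAc)3 oxidises 26 by one electron to the secondary C3' radical and 4-tert-butylcatechol hands over a hydrogen atom. Site selectivity of the lithiation over the benzylic methyl groups of ring A and the allylic positions is secured by the carbonyl-directed deprotonation, the ester carbonyl is shielded from the organolithium reagents by its two ortho isopropyl groups, and loss of the alkyl rather than the phenyl group from 26 follows from the far greater stability of a secondary alkyl radical. The C12'=C13' alkene is too remote from C3' for cyclisation and inert to all reagents, so the junction is obtained saturated without any hydrogenation.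

Step 14
Reactants: 27 (2R)-6-(TBS-oxy)-2,5,7,8-tetramethyl-2-[(4R,8S)-4,8,12-trimethyltridec-12-en-1-yl]chromane
Product: 28 (2R)-2,5,7,8-tetramethyl-2-[(4R,8S)-4,8,12-trimethyltridec-12-en-1-yl]chroman-6-ol
Conditions: n-Bu4NF, THF, 0 °C, argon; aq. NH4Cl
Reagents that add atoms: none
Why: Fluoride-mediated desilylation is driven by the strong Si–F bond, touches neither the alkene nor any stereocentre, and exclusion of air protects the liberated chromanol from oxidation.

## Compound list

1 | (S)-Trolox, (2S)-6-hydroxy-2,5,7,8-tetramethylchromane-2-carboxylic acid | O=C(O)[C@]1(C)CCc2c(C)c(O)c(C)c(C)c2O1 | starting material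
2 | methyl (2S)-6-hydroxy-2,5,7,8-tetramethylchromane-2-carboxylate | COC(=O)[C@]1(C)CCc2c(C)c(O)c(C)c(C)c2O1 | intermediate
3 | methyl (2S)-6-(TBS-oxy)-2,5,7,8-tetramethylchromane-2-carboxylate | COC(=O)[C@]1(C)CCc2c(C)c(O[Si](C)(C)C(C)(C)C)c(C)c(C)c2O1 | intermediate
4 | (2S)-6-(TBS-oxy)-2,5,7,8-tetramethylchromane-2-carbaldehyde | O=C[C@]1(C)CCc2c(C)c(O[Si](C)(C)C(C)(C)C)c(C)c(C)c2O1 | intermediate
5 | ethyl (triphenylphosphoranylidene)acetate | CCOC(=O)C=P(c1ccccc1)(c1ccccc1)c1ccccc1 | starting material
6 | ethyl (E)-3-[(2S)-6-(TBS-oxy)-2,5,7,8-tetramethylchroman-2-yl]prop-2-enoate | CCOC(=O)/C=C/[C@]1(C)CCc2c(C)c(O[Si](C)(C)C(C)(C)C)c(C)c(C)c2O1 | intermediate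
7 | ethyl 3-[(2S)-6-(TBS-oxy)-2,5,7,8-tetramethylchroman-2-yl]propanoate | CCOC(=O)CC[C@]1(C)CCc2c(C)c(O[Si](C)(C)C(C)(C)C)c(C)c(C)c2O1 | intermediate
8 | 3-[(2S)-6-(TBS-oxy)-2,5,7,8-tetramethylchroman-2-yl]propan-1-ol | OCCC[C@]1(C)CCc2c(C)c(O[Si](C)(C)C(C)(C)C)c(C)c(C)c2O1 | intermediate
9 | 3-[(2S)-6-(TBS-oxy)-2,5,7,8-tetramethylchroman-2-yl]propyl 2,4,6-triisopropylbenzoate | CC(C)c1cc(C(C)C)c(C(=O)OCCC[C@]2(C)CCc3c(C)c(O[Si](C)(C)C(C)(C)C)c(C)c(C)c3O2)c(C(C)C)c1 | intermediate
10 | 5-bromo-2-methylpent-1-ene | C=C(C)CCCBr | starting material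
11 | (R)-β-butyrolactone, (4R)-4-methyloxetan-2-one | C[C@@H]1CC(=O)O1 | starting material
12 | (4-methylpent-4-en-1-yl)magnesium bromide | C=C(C)CCC[Mg]Br | intermediate
13 | (3R)-3,7-dimethyloct-7-enoic acid | C=C(C)CCC[C@@H](C)CC(=O)O | intermediate
14 | (3R)-3,7-dimethyloct-7-en-1-ol | C=C(C)CCC[C@@H](C)CCO | intermediate
15 | (6R)-8-bromo-2,6-dimethyloct-1-ene | C=C(C)CCC[C@@H](C)CCBr | intermediate
16 | bis(4,4,5,5-tetramethyl-1,3,2-dioxaborolan-2-yl)methane | CC1(C)OB(CB2OC(C)(C)C(C)(C)O2)OC1(C)C | starting material
17 | sodium (4,4,5,5-tetramethyl-1,3,2-dioxaborolan-2-yl)methanide | [Na+].[CH2-]B1OC(C)(C)C(C)(C)O1 | intermediate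
18 | 2-[(4S)-4,8-dimethylnon-8-en-1-yl]-4,4,5,5-tetramethyl-1,3,2-dioxaborolane | C=C(C)CCC[C@@H](C)CCCB1OC(C)(C)C(C)(C)O1 | intermediate
19 | ethyl N,N-diisopropylcarbamate | CCOC(=O)N(C(C)C)C(C)C | starting material
20 | (S)-1-lithioethyl N,N-diisopropylcarbamate, present as its (−)-sparteine complex | [Li][C@@H](C)OC(=O)N(C(C)C)C(C)C | intermediate
21 | lithium boronate complex of 18 and 20 (boron bears C5' and the S carbamoyloxyethyl carbon) | [Li+].C=C(C)CCC[C@@H](C)CCC[B-]1([C@@H](C)OC(=O)N(C(C)C)C(C)C)OC(C)(C)C(C)(C)O1 | intermediate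
22 | 2-[(2R,6S)-6,10-dimethylundec-10-en-2-yl]-4,4,5,5-tetramethyl-1,3,2-dioxaborolane | C=C(C)CCC[C@@H](C)CCC[C@@H](C)B1OC(C)(C)C(C)(C)O1 | intermediate
23 | C3'-lithiated 9 as its TMEDA complex (C3' both configurations, C2 as in 9) | CC(C)c1cc(C(C)C)c(C(=O)OC([Li])CC[C@]2(C)CCc3c(C)c(O[Si](C)(C)C(C)(C)C)c(C)c(C)c3O2)c(C(C)C)c1 | intermediate
24 | lithium boronate complex of 22 and 23 (boron bears C4' and C3'; C3' both epimers; C2, C4', C8' arranged as in 28) | [Li+].C=C(C)CCC[C@@H](C)CCC[C@@H](C)[B-]1(C(CC[C@]2(C)CCc3c(C)c(O[Si](C)(C)C(C)(C)C)c(C)c(C)c3O2)OC(=O)c2c(C(C)C)cc(C(C)C)cc2C(C)C)OC(C)(C)C(C)(C)O1 | intermediate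
25 | C3'-(pinacolatoboryl) derivative of 27 (C3' both epimers; C2, C4', C8' arranged as in 28) | C=C(C)CCC[C@@H](C)CCC[C@@H](C)C(CC[C@]1(C)CCc2c(C)c(O[Si](C)(C)C(C)(C)C)c(C)c(C)c2O1)B1OC(C)(C)C(C)(C)O1 | intermediate
26 | lithium B-phenyl boronate complex of 25 | [Li+].C=C(C)CCC[C@@H](C)CCC[C@@H](C)C(CC[C@]1(C)CCc2c(C)c(O[Si](C)(C)C(C)(C)C)c(C)c(C)c2O1)[B-]1(c2ccccc2)OC(C)(C)C(C)(C)O1 | intermediate
27 | (2R)-6-(TBS-oxy)-2,5,7,8-tetramethyl-2-[(4R,8S)-4,8,12-trimethyltridec-12-en-1-yl]chromane | C=C(C)CCC[C@@H](C)CCC[C@@H](C)CCC[C@]1(C)CCc2c(C)c(O[Si](C)(C)C(C)(C)C)c(C)c(C)c2O1 | intermediate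
28 | (2R)-2,5,7,8-tetramethyl-2-[(4R,8S)-4,8,12-trimethyltridec-12-en-1-yl]chroman-6-ol | C=C(C)CCC[C@@H](C)CCC[C@@H](C)CCC[C@]1(C)CCc2c(C)c(O)c(C)c(C)c2O1 | target

## Step count and risks

Total step count: 14.

Longest linear sequence: 9 steps (steps 1–7, 13 and 14, from (S)-Trolox). The right half takes 5 steps (steps 8–12).

**Step 13.**
- What may go wrong: competing lateral lithiation of the ring A methyl groups or silyl migration, slow boronate formation at the hindered secondary boronic ester, or incomplete oxidative protodeboronation.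
- Fallback: the boron tether is replaced by a copper-catalysed SN2 alkyl–alkyl cross-coupling with inversion. It sets out from 15 and 8 and comes back at 27.
- Compound 15 is turned with Mg in THF into [(3R)-3,7-dimethyloct-7-en-1-yl]magnesium bromide F1.
- F1 opens (S)-propylene oxide at its CH2 group under CuI catalysis to give (2S,6R)-6,10-dimethylundec-10-en-2-ol F2.
- TsCl in pyridine converts F2 into (2S,6R)-6,10-dimethylundec-10-en-2-yl 4-methylbenzenesulfonate F3.
- Alcohol 8 is converted by an Appel reaction (CBr4, PPh3) into tert-butyl{[(2S)-2-(3-bromopropyl)-2,5,7,8-tetramethylchroman-6-yl]oxy}dimethylsilane F4.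
- F4 gives with Mg {3-[(2S)-6-(TBS-oxy)-2,5,7,8-tetramethylchroman-2-yl]propyl}magnesium bromide F5.
- F5 and F3 are coupled with CuI, TMEDA and LiOMe in THF at 0 °C. Displacement of the secondary tosylate with inversion should give the 4'R centre of 27.

**Step 12.**
- What may go wrong: incomplete enantioselection in the deprotonation, or sluggish migration against the poor carbamate leaving group.
- Fallback: the carbenoid homologation is replaced by an alkene hydrofunctionalisation. It sets out from 15, bypasses 18 and comes back at 22.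
- Bromide 15 is coupled with allylmagnesium bromide (cat. Li2CuCl4, THF) to give (6S)-6,10-dimethylundeca-1,10-diene F6.
- The monosubstituted alkene of F6 then undergoes a copper-catalysed enantioselective Markovnikov protoboration (CuCl, a bulky chiral N-heterocyclic carbene ligand of the antipode that leads to the R product, B2pin2, NaOt-Bu, MeOH).
- The more hindered 1,1-disubstituted alkene should stay untouched.

**Step 8.**
- What may go wrong: attack at the acyl carbon of the lactone instead of the alkyl C–O carbon, or base-induced elimination to crotonate.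
- Fallback: the chiral-pool SN2 opening is replaced by a catalytic asymmetric conjugate addition. It sets out from 12 and comes back at 14.
- Grignard reagent 12 is added to methyl (E)-crotonate with CuBr·SMe2 and a Josiphos-type ferrocenyl diphosphine (the ligand enantiomer that leads to the R ester) in t-BuOMe at −75 °C to give methyl (3R)-3,7-dimethyloct-7-enoate F7.
- LiAlH4 reduces F7 to 14.

Further compounds
F1 | step 13 | [(3R)-3,7-dimethyloct-7-en-1-yl]magnesium bromide | C=C(C)CCC[C@@H](C)CC[Mg]Br
F2 | step 13 | (2S,6R)-6,10-dimethylundec-10-en-2-ol | C=C(C)CCC[C@@H](C)CCC[C@H](C)O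
F3 | step 13 | (2S,6R)-6,10-dimethylundec-10-en-2-yl 4-methylbenzenesulfonate | C=C(C)CCC[C@@H](C)CCC[C@H](C)OS(=O)(=O)c1ccc(C)cc1
F4 | step 13 | tert-butyl{[(2S)-2-(3-bromopropyl)-2,5,7,8-tetramethylchroman-6-yl]oxy}dimethylsilane | BrCCC[C@]1(C)CCc2c(C)c(O[Si](C)(C)C(C)(C)C)c(C)c(C)c2O1
F5 | step 13 | {3-[(2S)-6-(TBS-oxy)-2,5,7,8-tetramethylchroman-2-yl]propyl}magnesium bromide | Br[Mg]CCC[C@]1(C)CCc2c(C)c(O[Si](C)(C)C(C)(C)C)c(C)c(C)c2O1
F6 | step 12 | (6S)-6,10-dimethylundeca-1,10-diene | C=C(C)CCC[C@@H](C)CCCC=C
F7 | step 8 | methyl (3R)-3,7-dimethyloct-7-enoate | C=C(C)CCC[C@@H](C)CC(=O)OC
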